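All runs were generated by integration for substances that don't exist, and the scatter is random.

The vessel is closed, stirred and isothermal. It holds a racemate with reagent, free catalyst and precatalyst, and beta and epsilon are one recipe stopped at different times.

in all of them: left-handed substrate 0.085 M; right-handed substrate 0.085 M; reagent 0.213 M; free catalyst 0.85 mM

| run | precatalyst | remark | time |
|---|---|---|---|
| north | 0.21 mM | run made earlier |  |
| beta | 0.43 mM |  | 4.0 min |
| epsilon | 0.43 mM |  | 2.0 min |

north run (percent of the left-handed substrate and right-handed substrate together charged)

| time / s | right-handed substrate / % | left-handed substrate / % |
|---|---|---|
| 10.0 | 46.8 | 22.2 |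
| 15.0 | 45.6 | 14.6 |
| 20.0 | 45.5 | 11.0 |
| 30.0 | 44.6 | 7.1 |
| 50.0 | 40.7 | 3.8 |

(readings scatter by 1 percentage point)

- free catalyst is single-handed; left-handed substrate and right-handed substrate are mirror images of each other, charged as a racemate, each of them at the stated concentration
- the numbers in the tables scatter by 1 percentage point (one standard deviation)
- an excess is the difference of the two amounts in percent of their sum
- an excess is below zero if the other one leads
- no earlier run changes the charge of precatalyst; that part of a forecast is a guess

- which one finishes higher in excess of right-handed substrate over left-handed substrate among what is left of the two ("neither" within 2 percentage points) (beta / epsilon / neither)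
- excess of right-handed substrate over left-handed substrate among what is left of the two at the end, beta
- excess of right-handed substrate over left-handed substrate among what is left of the two at the end, epsilon

We start from rates. In the north run, left-handed substrate falls per unit amount at 0.0702 s⁻¹ early and at 0.0313 s⁻¹ late, as read through the scatter. That is a slowing by a factor 2.24. By balance, taking one reagent per substrate lost, reagent goes from 68.2% to 58.6% of its charge, a factor of 1.16, which is less. So we suspect a feed: right-handed substrate is being handed over to left-handed.

Freeze the right-handed amount, and left-handed sits where handover balances drain (pseudo-first-order at the reagent of the moment). Call handover over drain, each per unit amount, the handover ratio R. Left over right is then R/(1+R), so the excess is 1/(1+2R). The last north reading gives R = 0.103, a reading we take to be high if part of the charged left-handed substrate still stands in it.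

We guess that handover grows with precatalyst and time, and that drain follows reagent. North ended with 55.7% of its reagent. Beta, with the substrate nearly used, would hold 20.2%. Epsilon, we take, would hold 40.1%. Hence R is 2.79 for beta and 0.702 for epsilon, so we reckon excesses of about 15.2% and 41.6%: the longer flask, beta, ends lower.

The forecast differs: it names beta, with 97% for beta and 94% for epsilon, and says “The longer run should finish higher”.

The flasks give 28.9% for beta and 62.5% for epsilon, so epsilon finishes higher.

    2 reagent → self-condensation product (k = 0.00139 M⁻¹ s⁻¹)
    left-handed substrate + racemization catalyst ⇌ right-handed substrate + racemization catalyst, rate k2*[racemization catalyst]*[left-handed substrate] forward; the back reaction follows from the equilibrium constant (k = 153 M⁻¹ s⁻¹)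
    precatalyst → racemization catalyst (k = 0.00154 s⁻¹)
    reagent + free catalyst + right-handed substrate → free catalyst + right-handed product (k = 30.1 M⁻² s⁻¹)
    reagent + free catalyst + left-handed substrate → free catalyst + left-handed product (k = 529 M⁻² s⁻¹)

In beta, 46.1% of the substrate had reacted by 0.400 min and 75.5% by 2.00 min, with racemization catalyst at 16.9% of the precatalyst charge. By 4.0 min that catalyst stood at 30.9%, reagent had fallen from 37.6% to 24.1% of its own charge, and right-handed substrate from 19.9% to 5.37% of the two substrates charged together. A neighbour of beta, charged with 0.085 M of reagent, kept 0.872% of it at 4.00 min, so our reckoned R becomes 162 and the excess 0.308%. That flask ended at 1.33%.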